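## Retrosynthetic overview

1. The target is reached from its doubly protected form (phenolic MOM ether, benzylic TBS ether) by one acidic methanolysis.
2. The strategy rests on ring A, the hexasubstituted benzene (C1 CO2Me, C2 aryloxy, C3 H, C4 CH3, C5 prenyl, C6 OH). Its C1–C6–C5–C4 segment is a 4-oxygenated 6-methyl-5-prenyl-2-pyranone-3-carboxylate, and its C2–C3 pair is the ethynyl ether of the ring B phenol. Bonds C1–C2 and C3–C4 are made by an inverse-demand [4+2] cycloaddition, and CO2 is then expelled.
3. Pyranone: dehydroacetic acid → methyl 3,5-dioxohexanoate → C4 prenylation → lactonisation → C3 bromination, MOM protection, palladium-catalysed methoxycarbonylation.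
4. Ynol ether: 2,4-dimethoxybenzaldehyde → 2,4-dimethoxyphenol → ortho-formylation → dichlorovinyl ether from trichloroethylene → reduction, silylation → n-BuLi.
5. Ring order: ring B is bought; the pyranone ring is built second and is sacrificed; ring A is closed last.

Key step: step 13

Remark: the target has no stereocentre. The C4 centre of 4 and the bridgeheads of 20 are racemic and are destroyed, and the (E) geometry of 14–16 is erased in step 12. Ring A locants in the names of 21, 22 and F1–F4 follow the numbering used above (C1 = ester carbon).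

## Route

Step 1
Reactants: 1 dehydroacetic acid (3-acetyl-4-hydroxy-6-methyl-2H-pyran-2-one)
Product: 2 methyl 3,5-dioxohexanoate
Conditions: Mg(OMe)2, MeOH, reflux; then aq. HCl
Reagents that add atoms: magnesium methoxide, CO[Mg]OC; methanol, CO
Why: Methoxide opens the lactone and a retro-Claisen deacetylation of the resulting 2-acetyl-3,5-dioxo ester, held as its magnesium chelate, should leave the diketo ester (lactone methanolysis followed by retro-Claisen cleavage).

Step 2
Reactants: 2 methyl 3,5-dioxohexanoate; 3 prenyl bromide (1-bromo-3-methylbut-2-ene)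
Product: 4 methyl 4-acetyl-7-methyl-3-oxooct-6-enoate (the diketo ester with prenyl on C4; racemic, enolised)
Conditions: NaH (1.0 equiv), THF, 0 °C; then 3, 0 °C to rt
Reagents that add atoms: none
Why: The monoanion resides on C4, the most acidic carbon between the two ketones, and should be C-alkylated at the primary carbon of the allylic bromide (SN2 alkylation of a β-diketone enolate), one equivalent of base keeping C2 untouched.

Step 3
Reactants: 4 methyl 4-acetyl-7-methyl-3-oxooct-6-enoate
Product: 5 4-hydroxy-6-methyl-5-(3-methylbut-2-enyl)-2H-pyran-2-one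
Conditions: DBU, PhMe, reflux; then aq. HCl
Reagents that add atoms: none
Why: Base-promoted lactonisation (intramolecular transesterification): the enol oxygen of the acetyl group attacks the methyl ester in a 6-exo-trig closure, and the stable pyranonate anion drains the equilibrium.

Step 4
Reactants: 5 4-hydroxy-6-methyl-5-(3-methylbut-2-enyl)-2H-pyran-2-one
Product: 6 3-bromo-4-hydroxy-6-methyl-5-(3-methylbut-2-enyl)-2H-pyran-2-one
Conditions: NBS (1.0 equiv), THF, −40 to 0 °C, dark
Reagents that add atoms: N-bromosuccinimide, O=C1CCC(=O)N1Br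
Why: Electrophilic halogenation of the enolised 1,3-dicarbonyl at C3, its only free nucleophilic carbon, should be much faster at low temperature than attack of one equivalent of NBS on the trisubstituted alkene.

Step 5
Reactants: 6 3-bromo-4-hydroxy-6-methyl-5-(3-methylbut-2-enyl)-2H-pyran-2-one
Product: 7 3-bromo-4-(methoxymethoxy)-6-methyl-5-(3-methylbut-2-enyl)-2H-pyran-2-one
Conditions: MOMCl, i-Pr2NEt, CH2Cl2, 0 °C to rt
Reagents that add atoms: chloromethyl methyl ether, COCCl
Why: O-alkylation of the acidic 4-hydroxyl by the hard chloromethyl ether (Williamson-type acetal formation); C3 is blocked, and 4-O alkylation is expected over 2-O alkylation as for other 4-hydroxy-2-pyranones.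

Step 6
Reactants: 7 3-bromo-4-(methoxymethoxy)-6-methyl-5-(3-methylbut-2-enyl)-2H-pyran-2-one
Product: 8 methyl 4-(methoxymethoxy)-6-methyl-5-(3-methylbut-2-enyl)-2-oxo-2H-pyran-3-carboxylate
Conditions: Pd(OAc)2 (5 mol %), Xantphos (6 mol %), CO (3 bar), MeOH (10 equiv), Et3N, DMF, 70 °C
Reagents that add atoms: carbon monoxide, [C-]#[O+]; methanol, CO
Why: Palladium-catalysed alkoxycarbonylation (Heck carbonylation) of the vinyl bromide: oxidative addition to zerovalent palladium, CO insertion and methanolysis of the acylpalladium, 3-bromo-2-pyranones being established cross-coupling partners; methanol is kept low to spare the MOM group.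

Step 7
Reactants: 9 2,4-dimethoxybenzaldehyde
Product: 11 2,4-dimethoxyphenol, via 2,4-dimethoxyphenyl formate 10 (not isolated)
Conditions: mCPBA, CH2Cl2, 0 °C to rt; then K2CO3 (cat.), MeOH, rt
Reagents that add atoms: 3-chloroperoxybenzoic acid, OOC(=O)c1cccc(Cl)c1
Why: Baeyer–Villiger (Dakin-type) oxidation in which the electron-rich aryl group migrates to give the formate, which is methanolysed under mild base without touching the methyl ethers.

Step 8
Reactants: 11 2,4-dimethoxyphenol
Product: 12 2-hydroxy-3,5-dimethoxybenzaldehyde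
Conditions: MgCl2, Et3N, (CH2O)n, MeCN, reflux; then 1 M HCl
Reagents that add atoms: paraformaldehyde (formaldehyde), C=O
Why: Magnesium-mediated ortho-formylation (Casnati–Skattebøl reaction): the magnesium phenoxide delivers formaldehyde to the single free ortho position, and hydride transfer to a second formaldehyde oxidises the benzylic alkoxide to the aldehyde.

Step 9
Reactants: 12 2-hydroxy-3,5-dimethoxybenzaldehyde; 13 trichloroethylene
Product: 14 2-[(E)-1,2-dichloroethenyloxy]-3,5-dimethoxybenzaldehyde
Conditions: K2CO3, DMF, 70 °C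
Reagents that add atoms: none
Why: Base dehydrochlorinates 13 to dichloroacetylene in situ and the phenoxide adds to it in anti fashion (elimination–addition vinylic substitution), giving the (E)-dichlorovinyl ether while the aldehyde is untouched by carbonate.

Step 10
Reactants: 14 2-[(E)-1,2-dichloroethenyloxy]-3,5-dimethoxybenzaldehyde
Product: 15 {2-[(E)-1,2-dichloroethenyloxy]-3,5-dimethoxyphenyl}methanol
Conditions: NaBH4, MeOH, 0 °C
Reagents that add atoms: none
Why: Borohydride reduction of the aldehyde; the dichlorovinyl ether is inert to NaBH4.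

Step 11
Reactants: 15 {2-[(E)-1,2-dichloroethenyloxy]-3,5-dimethoxyphenyl}methanol
Product: 16 tert-butyl{2-[(E)-1,2-dichloroethenyloxy]-3,5-dimethoxybenzyloxy}dimethylsilane
Conditions: TBSCl, imidazole, DMF, rt
Reagents that add atoms: tert-butyldimethylsilyl chloride, CC(C)(C)[Si](C)(C)Cl
Why: Imidazole-promoted silylation of the primary alcohol, which masks the only acidic proton before the organolithium step.

Step 12
Reactants: 16 tert-butyl{2-[(E)-1,2-dichloroethenyloxy]-3,5-dimethoxybenzyloxy}dimethylsilane
Product: 19 tert-butyl[2-(ethynyloxy)-3,5-dimethoxybenzyloxy]dimethylsilane, via chloroethynyl aryl ether 17 (not isolated), via lithium aryloxyacetylide 18 (not isolated)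
Conditions: n-BuLi (2.2 equiv), THF, −78 to −40 °C; then MeOH, −78 °C
Reagents that add atoms: none
Why: Dehydrochlorination by the first equivalent of n-BuLi and chlorine–lithium exchange by the second give the lithium acetylide, which is protonated cold (the standard dichlorovinyl ether route to ynol ethers); 19 is used at once.

Step 13
Reactants: 8 methyl 4-(methoxymethoxy)-6-methyl-5-(3-methylbut-2-enyl)-2-oxo-2H-pyran-3-carboxylate; 19 tert-butyl[2-(ethynyloxy)-3,5-dimethoxybenzyloxy]dimethylsilane
Product: 21 methyl 2-[2-(tert-butyldimethylsilyloxymethyl)-4,6-dimethoxyphenoxy]-6-(methoxymethoxy)-4-methyl-5-(3-methylbut-2-enyl)benzoate, via bridged bicyclic lactone 20 (not isolated)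
Conditions: o-xylene, 140 °C, sealed tube, BHT (cat.); 19 (2 equiv) added in portions
Reagents that add atoms: none
Why: Pyranone 8 is an electron-poor diene (C3=C4–C5=C6, lowered in energy by the C3 ester and the lactone carbonyl) and 19 an electron-rich dienophile, so an inverse-electron-demand Diels–Alder reaction should join the terminal alkyne CH to C6 of 8 (future C4 of ring A) and the oxygen-bearing alkyne carbon to C3 (future C1), giving the 2-oxabicyclo[2.2.2]octadienone 20. The closest known reaction type is the cycloaddition of 2-pyranone-3-carboxylates with ynol ethers, ynamines and ketene acetals followed by decarboxylative aromatisation. Ring A is closed in this intermolecular [4+2] step, which forms the sigma bonds C1–C2 and C3–C4 together, and retro-[4+2] loss of CO2 from 20 then makes the ring aromatic and the sequence irreversible without an oxidant. No stereocentre is created in the product, since the two bridgehead centres of 20 are racemic and vanish with CO2. The one selectivity needed is regiochemical, aryloxy next to the ester, and polarity matching secures it: the nucleophilic terminal carbon of the ynol ether attacks C6, the vinylogous electrophilic terminus of the dienoate, while the oxygen-stabilised cationic carbon is taken up by the malonate-like C3. The aryl ynol ether has no β-hydrogen for retro-ene fragmentation to a ketene, so it should tolerate the temperature this tetrasubstituted 4-alkoxy diene is expected to need, and its excess offsets its own oligomerisation.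

Step 14
Reactants: 21 methyl 2-[2-(tert-butyldimethylsilyloxymethyl)-4,6-dimethoxyphenoxy]-6-(methoxymethoxy)-4-methyl-5-(3-methylbut-2-enyl)benzoate
Product: 22 methyl 6-hydroxy-2-[2-(hydroxymethyl)-4,6-dimethoxyphenoxy]-4-methyl-5-(3-methylbut-2-enyl)benzoate (CNP0583011.0)
Conditions: HCl (1 M in MeOH), 0 °C to rt
Reagents that add atoms: none
Why: Acid-catalysed acetal exchange removes the MOM ether (labile ortho to the ester) and methanolysis removes the primary silyl ether in the same flask, the low temperature and the hydrogen-bonded, weakly nucleophilic salicylate phenol disfavouring chromane formation with the prenyl group.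

## Compound list

1 | dehydroacetic acid | CC(=O)C1=C(O)C=C(C)OC1=O | starting material
2 | methyl 3,5-dioxohexanoate | COC(=O)CC(=O)CC(C)=O | intermediate
3 | prenyl bromide | CC(C)=CCBr | starting material
4 | methyl 4-acetyl-7-methyl-3-oxooct-6-enoate (racemic, enolised) | COC(=O)CC(=O)C(CC=C(C)C)C(C)=O | intermediate
5 | 4-hydroxy-6-methyl-5-(3-methylbut-2-enyl)-2H-pyran-2-one | CC1=C(CC=C(C)C)C(O)=CC(=O)O1 | intermediate
6 | 3-bromo-4-hydroxy-6-methyl-5-(3-methylbut-2-enyl)-2H-pyran-2-one | CC1=C(CC=C(C)C)C(O)=C(Br)C(=O)O1 | intermediate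
7 | 3-bromo-4-(methoxymethoxy)-6-methyl-5-(3-methylbut-2-enyl)-2H-pyran-2-one | COCOC1=C(Br)C(=O)OC(C)=C1CC=C(C)C | intermediate
8 | methyl 4-(methoxymethoxy)-6-methyl-5-(3-methylbut-2-enyl)-2-oxo-2H-pyran-3-carboxylate | COC(=O)C1=C(OCOC)C(CC=C(C)C)=C(C)OC1=O | intermediate
9 | 2,4-dimethoxybenzaldehyde | COc1ccc(C=O)c(OC)c1 | starting material
10 | 2,4-dimethoxyphenyl formate | COc1ccc(OC=O)c(OC)c1 | intermediate
11 | 2,4-dimethoxyphenol | COc1ccc(O)c(OC)c1 | intermediate
12 | 2-hydroxy-3,5-dimethoxybenzaldehyde | COc1cc(C=O)c(O)c(OC)c1 | intermediate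
13 | trichloroethylene | ClC=C(Cl)Cl | starting material
14 | 2-[(E)-1,2-dichloroethenyloxy]-3,5-dimethoxybenzaldehyde | COc1cc(C=O)c(O/C(Cl)=C\Cl)c(OC)c1 | intermediate
15 | {2-[(E)-1,2-dichloroethenyloxy]-3,5-dimethoxyphenyl}methanol | COc1cc(CO)c(O/C(Cl)=C\Cl)c(OC)c1 | intermediate
16 | tert-butyl{2-[(E)-1,2-dichloroethenyloxy]-3,5-dimethoxybenzyloxy}dimethylsilane | COc1cc(CO[Si](C)(C)C(C)(C)C)c(O/C(Cl)=C\Cl)c(OC)c1 | intermediate
17 | tert-butyl[2-(chloroethynyloxy)-3,5-dimethoxybenzyloxy]dimethylsilane | COc1cc(CO[Si](C)(C)C(C)(C)C)c(OC#CCl)c(OC)c1 | intermediate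
18 | {[2-(tert-butyldimethylsilyloxymethyl)-4,6-dimethoxyphenoxy]ethynyl}lithium | COc1cc(CO[Si](C)(C)C(C)(C)C)c(OC#C[Li])c(OC)c1 | intermediate
19 | tert-butyl[2-(ethynyloxy)-3,5-dimethoxybenzyloxy]dimethylsilane | C#COc1c(CO[Si](C)(C)C(C)(C)C)cc(OC)cc1OC | intermediate
20 | methyl 5-[2-(tert-butyldimethylsilyloxymethyl)-4,6-dimethoxyphenoxy]-8-(methoxymethoxy)-1-methyl-7-(3-methylbut-2-enyl)-3-oxo-2-oxabicyclo[2.2.2]octa-5,7-diene-4-carboxylate (racemic) | COC(=O)C12C(=O)OC(C)(C=C1Oc1c(CO[Si](C)(C)C(C)(C)C)cc(OC)cc1OC)C(CC=C(C)C)=C2OCOC | intermediate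
21 | methyl 2-[2-(tert-butyldimethylsilyloxymethyl)-4,6-dimethoxyphenoxy]-6-(methoxymethoxy)-4-methyl-5-(3-methylbut-2-enyl)benzoate | COC(=O)c1c(Oc2c(CO[Si](C)(C)C(C)(C)C)cc(OC)cc2OC)cc(C)c(CC=C(C)C)c1OCOC | intermediate
22 | methyl 6-hydroxy-2-[2-(hydroxymethyl)-4,6-dimethoxyphenoxy]-4-methyl-5-(3-methylbut-2-enyl)benzoate | COC(=O)c1c(Oc2c(CO)cc(OC)cc2OC)cc(C)c(CC=C(C)C)c1O | target

## Step count and risks

Total step count: 14.
Longest linear sequence: 8 steps (steps 1–6, 13, 14; the ring B branch through steps 7–12, 13, 14 is equally long).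

Steps most likely to fail:

Step 13. The cycloaddition may be too slow for a tetrasubstituted, donor-substituted diene and a dienophile whose oxygen carries a 2,6-disubstituted aryl group, so that oligomerisation of the ynol ether outruns ring formation. The fallback keeps the pyranone benzannulation but makes the diaryl ether bond separately. It sets out from 8, which is heated with the smaller and more nucleophilic 1,1-bis(trimethylsilyloxy)ethene of the same polarity. After loss of CO2 and trimethylsilanol this should give methyl 6-(methoxymethoxy)-4-methyl-5-(3-methylbut-2-enyl)-2-(trimethylsilyloxy)benzoate F1, desilylated on mild aqueous work-up to the salicylate phenol methyl 2-hydroxy-6-(methoxymethoxy)-4-methyl-5-(3-methylbut-2-enyl)benzoate F2. Ullmann coupling of F2 with commercial 2-bromo-3,5-dimethoxybenzaldehyde (CuI, N,N-dimethylglycine, Cs2CO3, dioxane, 100 °C; the ortho-formyl group assists) would give methyl 2-(2-formyl-4,6-dimethoxyphenoxy)-6-(methoxymethoxy)-4-methyl-5-(3-methylbut-2-enyl)benzoate F3. NaBH4 in MeOH would reduce it to methyl 2-[2-(hydroxymethyl)-4,6-dimethoxyphenoxy]-6-(methoxymethoxy)-4-methyl-5-(3-methylbut-2-enyl)benzoate F4. The acidic methanolysis of step 14 then takes F4 to 22, where the fallback rejoins the route.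

Step 4. Chemoselectivity may be lost through bromonium formation at the prenyl double bond and capture by the neighbouring 4-hydroxyl (bromo-etherification) instead of substitution at C3. The fallback avoids electrophilic halogen and bypasses steps 4–6. It sets out from 5, which with methyl chloroformate and Et3N in CH2Cl2 should give methyl 6-methyl-5-(3-methylbut-2-enyl)-2-oxo-2H-pyran-4-yl carbonate F5. DMAP with Et3N in warm toluene is then expected to move the methoxycarbonyl group from O4 to C3, an acyl-transfer-catalysed O-to-C shift of the Steglich type that is routine for acyl groups on 4-hydroxy-2-pyranones but less documented for alkoxycarbonyl groups; it is driven by formation of the chelated, more acidic tricarbonyl enol and gives methyl 4-hydroxy-6-methyl-5-(3-methylbut-2-enyl)-2-oxo-2H-pyran-3-carboxylate F6. MOMCl and i-Pr2NEt then give 8, where the fallback rejoins the route.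

Step 2. Alkylation may go astray by reaction on oxygen or at C2, by double alkylation, or by premature lactonisation of the enolate followed by alkylation of the pyranone. The fallback fixes the position of the prenyl group from the start. It sets out from 3 and commercial methyl acetoacetate: the acetoacetate dianion (NaH, then n-BuLi, THF, 0 °C) is alkylated at its terminal carbon by 3 to give methyl 7-methyl-3-oxooct-6-enoate F7. The dianion of F7 (LDA, THF, −78 °C) is then acylated at C4 with N-methoxy-N-methylacetamide to give 4, where the fallback rejoins the route.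

## Further compounds

F1 | step 13 | methyl 6-(methoxymethoxy)-4-methyl-5-(3-methylbut-2-enyl)-2-(trimethylsilyloxy)benzoate | COC(=O)c1c(O[Si](C)(C)C)cc(C)c(CC=C(C)C)c1OCOC
F2 | step 13 | methyl 2-hydroxy-6-(methoxymethoxy)-4-methyl-5-(3-methylbut-2-enyl)benzoate | COC(=O)c1c(O)cc(C)c(CC=C(C)C)c1OCOC
F3 | step 13 | methyl 2-(2-formyl-4,6-dimethoxyphenoxy)-6-(methoxymethoxy)-4-methyl-5-(3-methylbut-2-enyl)benzoate | COC(=O)c1c(Oc2c(C=O)cc(OC)cc2OC)cc(C)c(CC=C(C)C)c1OCOC
F4 | step 13 | methyl 2-[2-(hydroxymethyl)-4,6-dimethoxyphenoxy]-6-(methoxymethoxy)-4-methyl-5-(3-methylbut-2-enyl)benzoate | COC(=O)c1c(Oc2c(CO)cc(OC)cc2OC)cc(C)c(CC=C(C)C)c1OCOC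
F5 | step 4 | methyl 6-methyl-5-(3-methylbut-2-enyl)-2-oxo-2H-pyran-4-yl carbonate | COC(=O)OC1=CC(=O)OC(C)=C1CC=C(C)C
F6 | step 4 | methyl 4-hydroxy-6-methyl-5-(3-methylbut-2-enyl)-2-oxo-2H-pyran-3-carboxylate | COC(=O)C1=C(O)C(CC=C(C)C)=C(C)OC1=O
F7 | step 2 | methyl 7-methyl-3-oxooct-6-enoate | COC(=O)CC(=O)CCC=C(C)C
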